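The single product comes first and the bis adduct follows it in the gamma, alpha and zeta runs, so before you take over the south flask, carry one number from them. Take the fraction of bis adduct in the sum c(single product) + c(bis adduct), and divide it once more by that sum, both as fractions of the starting material charged. The last readings give 1.17 for gamma, 1.10 for alpha and 1.17 for zeta, so I keep their mean, the bis number b = 1.15, a selectivity factor in disguise, and reckon the share as one minus b times the sum.

| flask | starting material | reagent | temperature | remark | time |
|---|---|---|---|---|---|
| gamma | 0.20 M | 0.19 M | 95 °C | run made earlier |  |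
| alpha | 0.20 M | 0.095 M | 106 °C | run made earlier |  |
| zeta | 0.20 M | 0.14 M | 95 °C | run made earlier |  |
| south | 0.20 M (fed, over 12 min) | 0.190 M |  | the addition at 60 °C, then warmed to 100 °C; the feed brings no volume worth counting | 20 min |
| north-east | 0.20 M | 0.190 M (fed, over 3.0 min) | 100 °C | all else is in the flask from the start; the feed brings no volume worth counting | 20 min |
| west | 0.20 M | 0.190 M | 100 °C | everything together at the start | 20 min |
| south-west | 0.20 M (fed, over 12 min) | 0.190 M | 100 °C | all else is in the flask from the start; the feed brings no volume worth counting | 20 min |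

| run | time / min | single product / % | bis adduct / % |
|---|---|---|---|
| gamma | 1.00 | 3.0 | 0 |
| gamma | 3.00 | 6.0 | 0.7 |
| gamma | 6.00 | 10.0 | 1.2 |
| gamma | 8.00 | 13.1 | 1.2 |
| gamma | 12.0 | 13.9 | 3.4 |
| gamma | 15.0 | 14.7 | 4.4 |
| gamma | 20.0 | 17.0 | 6.4 |
| alpha | 2.00 | 4.3 | 0.3 |
| alpha | 3.00 | 5.6 | 0.8 |
| alpha | 4.00 | 7.3 | 0.5 |
| alpha | 6.00 | 10.5 | 1.4 |
| alpha | 10.0 | 12.4 | 2.6 |
| alpha | 15.0 | 14.5 | 2.8 |
| alpha | 25.0 | 16.4 | 5.1 |
| zeta | 3.00 | 5.0 | 0 |
| zeta | 6.00 | 8.7 | 1.1 |
| zeta | 10.0 | 9.9 | 1.3 |
| zeta | 15.0 | 12.6 | 2.2 |
| zeta | 20.0 | 14.3 | 3.4 |
| zeta | 25.0 | 14.9 | 4.3 |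

(each reading ± 0.5 percentage points)



- the flask with the highest share of single product in single product plus bis adduct ("all alike" if they lie within 1.5 percentage points) (south / north-east / west / south-west / all alike)
- share of single product in single product plus bis adduct at the end, south
- share of single product in single product plus bis adduct at the end, north-east
- share of single product in single product plus bis adduct at the end, west
- share of single product in single product plus bis adduct at the end, south-west

You take over south with the reagent in the flask at 60 °C while starting material runs in for 12 min. Gamma and alpha at 6.00 min, with reagent taken as first order, give, as a reading with their scatter, a speed-up of 1.41 from 95 °C to 100 °C. Carried down, that estimate makes the cold stretch 15.5 times slower, so its 12 min count for less than the 8.00 min after warming, and I count turnovers in those. These equal 11.3 min at 95 °C, near the gamma reading at 12.0 min, whose sum 17.3% puts south at 80.2% when you come at 20 min. The other flasks stay hot for 20 min, longer than south, so I put south first. Don't warm it early or leave it hot past 20 min: in gamma the sum went on rising, from 17.3% at 12.0 min to 23.4% at 20.0 min.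

The forecast says south, with 78% for south, 72% for north-east, 70% for west and 75% for south-west, on the ground that “share falls as conversion rises”; its south figure lies below mine.

The flask puts south first, with 80.9% for south against 72.1% for north-east, 71.2% for west and 75.3% for south-west.

    reagent ⇌ dormant form (K = 0.380, k = 0.0760 min⁻¹, Ea = 102 kJ mol⁻¹, ΔH = −52.0 kJ mol⁻¹)
    reagent + bis adduct → tris adduct (k = 0.420 M⁻¹ min⁻¹, Ea = 63.0 kJ mol⁻¹)
    single product ⇌ isomer of the product (K = 0.420, k = 0.160 min⁻¹, Ea = 97.0 kJ mol⁻¹, ΔH = 43.0 kJ mol⁻¹)
    starting material + reagent → single product (k = 0.240 M⁻¹ min⁻¹, Ea = 94.0 kJ mol⁻¹)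
    reagent + single product → bis adduct (k = 0.430 M⁻¹ min⁻¹, Ea = 72.0 kJ mol⁻¹)
    (constants at 100 °C)

At 20.0 min south held 14.1% single product and 3.33% bis adduct, with 77.2% of the starting material left, and that sum with the kept b gives 80.0%. The neighbouring flask, south with 0.11 M of reagent, held 9.42% single product and 1.31% bis adduct, for which b gives 87.7%, and its share stood at 87.8%.

The data were generated by integration on assumed constants, noise included.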